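**Plan**
1. Enabling feature: in the quinone ring C1(=O)–C2(OMe)=C3(Me)–C4(=O)–C5H=C6, the C5=C6 bond is conjugated to the exocyclic C7=CH2 on C6. This 1-(1-substituted vinyl)cyclohexene is the product pattern of ring-closing enyne metathesis, and the para-dioxygenated ring is a tautomer away from a 4-silyloxycyclohexa-2,5-dienone.
2. Retrosynthesis: quinone 23 ⇒ hydroquinone mono-silyl ether 22 (oxidative desilylation) ⇒ open-chain enynone 20 (cut ring bond C5=C6, return the CH2 of C7 to C5) ⇒ acid chloride 19 and alkyne 18 (cut the acyl–alkynyl bond C1–C6).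
3. Forward, ring fragment: methyl 2-oxobutanoate and acrolein give butenolide 6 (aldol bond C3–C4). Its lactone is a temporary ring that fixes C1 and C4 cis on C2=C3; it is opened (8), joined to 18 (20), and the carbocycle is closed last (step 11), then oxidised (step 12).
4. Forward, side chain: acetylide addition to a Weinreb amide makes C7–C8; Noyori transfer hydrogenation of ynone 13 sets C8 (S), which is carried unchanged; the Z ester comes from angelic acid.
5. Helpers: the TBS group and the alcohol oxidation level at C4 (ketone level at C1) make the metathesis product aromatise; both are removed in step 12. The C4 carbinol centre is left uncontrolled because aromatisation erases it.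

Key step: step 11

Remark: locants C1–C8 follow the target (ring C1 = carbonyl next to the methoxy carbon C2, C3 = methyl carbon, C4 = second carbonyl, C5 = ring CH, C6 = ring carbon bearing the chain, C7 = C(=CH2), C8 = stereogenic carbinol carbon). Compounds 4–8 and 19–21 are racemic or epimeric at C4.

**Step 1**
Reactants: 1 methyl 2-oxobutanoate
Product: 2 methyl (Z)-2-(trimethylsilyloxy)but-2-enoate
Conditions: TMSCl, Et3N, CH2Cl2, 0 → 25 °C
Reagents that add atoms: chlorotrimethylsilane, C[Si](C)(C)Cl
Why: Silyl enol ether formation by soft enolisation of the α-keto ester at its only enolisable position gives the nucleophile for the aldol step.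

**Step 2**
Reactants: 2 methyl (Z)-2-(trimethylsilyloxy)but-2-enoate; 3 acrolein
Product: 5 3-hydroxy-4-methyl-5-vinylfuran-2(5H)-one (racemic), via silylated aldol adduct 4 (not isolated)
Conditions: Sc(OTf)3 (10 mol %), CH2Cl2, −78 → −20 °C; then 1 M HCl, MeOH, 25 °C
Reagents that add atoms: none
Why: A Lewis-acid-catalysed Mukaiyama aldol addition to the aldehyde carbon of acrolein (1,2-addition) forms C3–C4, and acid then removes the silyl group and closes the γ-hydroxy α-keto ester to the enolised lactone (isotetronic acid formation); the new carbinol centre is racemic and is erased in step 11.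

**Step 3**
Reactants: 5 3-hydroxy-4-methyl-5-vinylfuran-2(5H)-one
Product: 6 3-methoxy-4-methyl-5-vinylfuran-2(5H)-one (racemic)
Conditions: Me2SO4, K2CO3, acetone, 25 °C
Reagents that add atoms: dimethyl sulfate, COS(=O)(=O)OC
Why: O-Methylation of the acidic enol with a hard methylating agent and carbonate base installs the methoxy group on C2, next to the future C1 carbonyl.

**Step 4**
Reactants: 6 3-methoxy-4-methyl-5-vinylfuran-2(5H)-one
Product: 8 tert-butyldimethylsilyl (2E)-4-(tert-butyldimethylsilyloxy)-2-methoxy-3-methylhexa-2,5-dienoate, via potassium hydroxy-dienoate 7 (not isolated)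
Conditions: KOH (1.0 equiv), THF/H2O, 0 °C; evaporate; TBSCl (2.5 equiv), imidazole, DMF, 25 °C
Reagents that add atoms: potassium hydroxide, [K+].[OH-]; tert-butyldimethylsilyl chloride, CC(C)(C)[Si](C)(C)Cl
Why: Lactone saponification followed by exhaustive silylation of the hydroxy carboxylate gives the open chain, in which the former ring has fixed the carbinol carbon and the carboxyl carbon cis on the tetrasubstituted alkene (2E by priority rules).

**Step 5**
Reactants: 9 4-methylpent-3-enoic acid
Product: 10 N-methoxy-N,4-dimethylpent-3-enamide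
Conditions: MeNHOMe·HCl, EDC·HCl, N-methylmorpholine, CH2Cl2, 0 → 25 °C
Reagents that add atoms: N,O-dimethylhydroxylamine hydrochloride, CNOC.Cl
Why: A carbodiimide amide coupling gives the Weinreb amide under conditions that do not move the β,γ-double bond.

**Step 6**
Reactants: 10 N-methoxy-N,4-dimethylpent-3-enamide; 11 ethynyltrimethylsilane
Product: 13 6-methyl-1-(trimethylsilyl)hept-5-en-1-yn-3-one, via lithium (trimethylsilyl)acetylide 12 (not isolated)
Conditions: 11, n-BuLi, THF, −78 °C; then 10, −78 → −20 °C; cold 1 M HCl
Reagents that add atoms: none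
Why: In this Weinreb ketone synthesis the chelated tetrahedral intermediate stops the acetylide at mono-addition (bond C7–C8), and the cold acidic quench releases the ynone without conjugating the β,γ-alkene.

**Step 7**
Reactants: 13 6-methyl-1-(trimethylsilyl)hept-5-en-1-yn-3-one
Product: 14 (S)-6-methyl-1-(trimethylsilyl)hept-5-en-1-yn-3-ol
Conditions: Ru[(S,S)-TsNCH(Ph)CH(Ph)NH](p-cymene) (1 mol %), i-PrOH, 25 °C
Reagents that add atoms: none
Why: In this Noyori asymmetric transfer hydrogenation of an alkynyl ketone the alkynyl group takes the place an aryl group occupies in the Ru–H/N–H transition state, so the (S,S) catalyst should deliver the (S)-carbinol at C8, and the base-free medium spares the β,γ-unsaturated ketone.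

**Step 8**
Reactants: 14 (S)-6-methyl-1-(trimethylsilyl)hept-5-en-1-yn-3-ol
Product: 15 (S)-6-methylhept-5-en-1-yn-3-ol
Conditions: K2CO3 (0.2 equiv), MeOH, 0 → 25 °C
Reagents that add atoms: none
Why: Methanolic carbonate protodesilylates the alkynylsilane and leaves the carbinol centre untouched.

**Step 9**
Reactants: 15 (S)-6-methylhept-5-en-1-yn-3-ol; 16 angelic acid [(Z)-2-methylbut-2-enoic acid]
Product: 18 (S)-6-methylhept-5-en-1-yn-3-yl (Z)-2-methylbut-2-enoate, via mixed anhydride 17 (not isolated)
Conditions: 16, 2,4,6-trichlorobenzoyl chloride, Et3N, toluene, 25 °C; then 15, 80 °C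
Reagents that add atoms: none
Why: A Yamaguchi-type mixed-anhydride esterification run without a nucleophilic catalyst acylates the oxygen with retention at C8 and should keep the Z geometry of the angelate.

**Step 10**
Reactants: 8 tert-butyldimethylsilyl (2E)-4-(tert-butyldimethylsilyloxy)-2-methoxy-3-methylhexa-2,5-dienoate; 18 (S)-6-methylhept-5-en-1-yn-3-yl (Z)-2-methylbut-2-enoate
Product: 20 (5S,9E)-11-(tert-butyldimethylsilyloxy)-9-methoxy-2,10-dimethyl-8-oxotrideca-2,9,12-trien-6-yn-5-yl (Z)-2-methylbut-2-enoate (both C11 epimers), via acid chloride 19 (not isolated)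
Conditions: 8, (COCl)2, DMF (cat.), CH2Cl2, 0 → 25 °C; evaporate; then 18, PdCl2(PPh3)2 (2 mol %), CuI (4 mol %), Et3N (1.2 equiv), THF, 25 °C
Reagents that add atoms: none
Why: Oxalyl chloride with catalytic DMF converts the silyl ester into the acid chloride under neutral conditions that keep the silyl ether, and an acyl Sonogashira coupling then forms the C1–C6 bond in the presence of the angelate ester.

**Step 11**
Reactants: 20 (5S,9E)-11-(tert-butyldimethylsilyloxy)-9-methoxy-2,10-dimethyl-8-oxotrideca-2,9,12-trien-6-yn-5-yl (Z)-2-methylbut-2-enoate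
Product: 22 (3S)-2-[5-(tert-butyldimethylsilyloxy)-2-hydroxy-3-methoxy-4-methylphenyl]-6-methylhepta-1,5-dien-3-yl (Z)-2-methylbut-2-enoate, via cyclohexadienone 21 (not isolated)
Conditions: second-generation Grubbs catalyst (H2IMes)(PCy3)Cl2Ru=CHPh (10 mol %), ethylene (1 atm), CH2Cl2, 40 °C
Reagents that add atoms: none
Why: Ring-closing enyne metathesis: the ruthenium alkylidene loads onto the monosubstituted C5=CH2 alkene, the Ru=C5 carbene adds across the C6≡C7 alkyne so that C5 bonds to C6, the ruthenacyclobutene opens to a C7 vinylcarbene, and methylidene transfer (ethylene or a second substrate alkene, no net gain of atoms) caps C7 as C=CH2 and releases cyclohexa-2,5-dienone 21. Because 21 carries H and OTBS on C4 para to the C1 carbonyl, it is the keto tautomer of a hydroquinone mono-ether and should aromatise in the flask to 22, which withdraws the new diene from further metathesis and erases the C4 centre, so both C4 epimers of 20 converge on one product. The closest known reaction type is the ring-closing enyne metathesis of 1,7-enynes to 1-(1-substituted vinyl)cyclohexenes, including variants in which the primary diene aromatises to a vinyl-substituted phenol. The one ring formed (the six-membered carbocycle C1–C6) closes in the exo mode, carbene carbon C5 attacking the proximal alkyne carbon C6 with the new carbene left exocyclic on C7; endo closure would give a seven-membered ring. No stereocentre is created and C8 is not touched. The step needs initiation at the terminal vinyl group and exo regiochemistry: the first is secured because that alkene is the only unhindered monosubstituted olefin (the alkyne is internal and flanked by a carbonyl and a branched carbinol carbon, the prenyl and angelate alkenes are trisubstituted), the second because the cis arrangement of C1 and C4 on C2=C3 puts C5 within reach of C6 only; if ethylene adds to the alkyne first, the resulting 2,3-disubstituted butadiene should still close between C5 and C6 by diene metathesis to the same product.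

**Step 12**
Reactants: 22 (3S)-2-[5-(tert-butyldimethylsilyloxy)-2-hydroxy-3-methoxy-4-methylphenyl]-6-methylhepta-1,5-dien-3-yl (Z)-2-methylbut-2-enoate
Product: 23 (3S)-2-(5-methoxy-4-methyl-3,6-dioxocyclohexa-1,4-dien-1-yl)-6-methylhepta-1,5-dien-3-yl (Z)-2-methylbut-2-enoate
Conditions: PhI(OAc)2 (1.1 equiv), MeCN/H2O (4:1), 0 °C
Reagents that add atoms: none
Why: Hypervalent-iodine oxidation of the free phenol generates a para-silyloxy phenoxenium species that loses the silyl group to water and gives the para-quinone (oxidative desilylation), under conditions mild enough for the angelate, the prenyl group and the 1,1-disubstituted alkene.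

**Compound list**
1 | methyl 2-oxobutanoate | CCC(=O)C(=O)OC | starting material
2 | methyl (Z)-2-(trimethylsilyloxy)but-2-enoate | C/C=C(\O[Si](C)(C)C)C(=O)OC | intermediate
3 | acrolein (prop-2-enal) | C=CC=O | starting material
4 | methyl 3-methyl-2-oxo-4-(trimethylsilyloxy)hex-5-enoate (diastereomers) | C=CC(O[Si](C)(C)C)C(C)C(=O)C(=O)OC | intermediate (not isolated)
5 | 3-hydroxy-4-methyl-5-vinylfuran-2(5H)-one (racemic) | C=CC1OC(=O)C(O)=C1C | intermediate
6 | 3-methoxy-4-methyl-5-vinylfuran-2(5H)-one (racemic) | C=CC1OC(=O)C(OC)=C1C | intermediate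
7 | potassium (2E)-4-hydroxy-2-methoxy-3-methylhexa-2,5-dienoate | C=CC(O)/C(C)=C(OC)\C(=O)[O-].[K+] | intermediate (not isolated)
8 | tert-butyldimethylsilyl (2E)-4-(tert-butyldimethylsilyloxy)-2-methoxy-3-methylhexa-2,5-dienoate | C=CC(O[Si](C)(C)C(C)(C)C)/C(C)=C(OC)\C(=O)O[Si](C)(C)C(C)(C)C | intermediate
9 | 4-methylpent-3-enoic acid | CC(C)=CCC(=O)O | starting material
10 | N-methoxy-N,4-dimethylpent-3-enamide | CC(C)=CCC(=O)N(C)OC | intermediate
11 | ethynyltrimethylsilane | C#C[Si](C)(C)C | starting material
12 | lithium (trimethylsilyl)acetylide | [Li]C#C[Si](C)(C)C | intermediate (not isolated)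
13 | 6-methyl-1-(trimethylsilyl)hept-5-en-1-yn-3-one | CC(C)=CCC(=O)C#C[Si](C)(C)C | intermediate
14 | (S)-6-methyl-1-(trimethylsilyl)hept-5-en-1-yn-3-ol | C[Si](C)(C)C#C[C@H](CC=C(C)C)O | intermediate
15 | (S)-6-methylhept-5-en-1-yn-3-ol | C#C[C@H](CC=C(C)C)O | intermediate
16 | angelic acid, (Z)-2-methylbut-2-enoic acid | C/C=C(/C)C(=O)O | starting material
17 | (Z)-2-methylbut-2-enoic 2,4,6-trichlorobenzoic anhydride | C/C=C(/C)C(=O)OC(=O)c1c(Cl)cc(Cl)cc1Cl | intermediate (not isolated)
18 | (S)-6-methylhept-5-en-1-yn-3-yl (Z)-2-methylbut-2-enoate | C#C[C@H](CC=C(C)C)OC(=O)/C(C)=C\C | intermediate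
19 | (2E)-4-(tert-butyldimethylsilyloxy)-2-methoxy-3-methylhexa-2,5-dienoyl chloride | C=CC(O[Si](C)(C)C(C)(C)C)/C(C)=C(OC)\C(Cl)=O | intermediate (not isolated)
20 | (5S,9E)-11-(tert-butyldimethylsilyloxy)-9-methoxy-2,10-dimethyl-8-oxotrideca-2,9,12-trien-6-yn-5-yl (Z)-2-methylbut-2-enoate (both C11 epimers) | C=CC(O[Si](C)(C)C(C)(C)C)/C(C)=C(OC)\C(=O)C#C[C@H](CC=C(C)C)OC(=O)/C(C)=C\C | intermediate
21 | (3S)-2-[3-(tert-butyldimethylsilyloxy)-5-methoxy-4-methyl-6-oxocyclohexa-1,4-dien-1-yl]-6-methylhepta-1,5-dien-3-yl (Z)-2-methylbut-2-enoate | C=C(C1=CC(O[Si](C)(C)C(C)(C)C)C(C)=C(OC)C1=O)[C@H](CC=C(C)C)OC(=O)/C(C)=C\C | intermediate (not isolated)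
22 | (3S)-2-[5-(tert-butyldimethylsilyloxy)-2-hydroxy-3-methoxy-4-methylphenyl]-6-methylhepta-1,5-dien-3-yl (Z)-2-methylbut-2-enoate | C=C(c1cc(O[Si](C)(C)C(C)(C)C)c(C)c(OC)c1O)[C@H](CC=C(C)C)OC(=O)/C(C)=C\C | intermediate
23 | (3S)-2-(5-methoxy-4-methyl-3,6-dioxocyclohexa-1,4-dien-1-yl)-6-methylhepta-1,5-dien-3-yl (Z)-2-methylbut-2-enoate | C=C(C1=CC(=O)C(C)=C(OC)C1=O)[C@H](CC=C(C)C)OC(=O)/C(C)=C\C | target

**Totals**
Total step count: 12. Longest linear sequence: 8 steps (steps 5–12, from 4-methylpent-3-enoic acid).

**Steps most likely to fail**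

Step 11. The electron-poor, doubly flanked alkyne may engage the ruthenium alkylidene only sluggishly. The C1 carbonyl may sequester the catalyst by chelation. Ethylene may slowly cleave the prenyl alkene. Fallback: setting out from 20, the C1 ketone would be reduced under Luche conditions (NaBH4, CeCl3·7H2O, MeOH, −78 °C) to the propargylic alcohol F1 (carbinol epimers). This electronically ordinary 1,7-enyne, without a conjugated carbonyl, would be closed by ring-closing enyne metathesis to the cyclohexa-2,5-dienol F2. Oxidation of the doubly allylic alcohol with MnO2 (CH2Cl2, 25 °C) would give dienone 21, which tautomerises, and the route is rejoined at 22.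

Step 10. The acid chloride may close back to the butenolide with loss of the silyl group. The amine base may move the propargylic hydrogen of the γ-acyloxy ynone (propargyl–allenyl shift, erosion at C8). The same detour also avoids relactonisation during the silylation of step 4. Fallback: setting out from 6, the lactone would be opened with Me2AlN(OMe)Me (from AlMe3 and MeNHOMe·HCl, CH2Cl2, 0 °C) to the hydroxy Weinreb amide F3. Silylation (TBSOTf, 2,6-lutidine, −78 °C) would give the silyl ether amide F4, and reduction with i-Bu2AlH (THF, −78 °C) the aldehyde F5. Addition of the alkynylzinc reagent made from 18 and Me2Zn (toluene, 0 → 25 °C; the ester is tolerated) would give the propargylic alcohol F1. Dess–Martin oxidation would return the route at 20.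

Step 12. The oxidant may attack the electron-rich α-substituted styrene or the ortho position (ortho-quinone or quinone methide formation) instead of giving clean para oxidation with loss of the silyl group. Fallback: setting out from 22, the aryl silyl ether would be cleaved with Bu4NF/AcOH (THF, 0 °C) to the free hydroquinone F6. This would be oxidised with Ag2O (Et2O, 25 °C) or air, and the route is rejoined at 23.

**Further compounds**
F1 | step 11 | (5S,9E)-11-(tert-butyldimethylsilyloxy)-8-hydroxy-9-methoxy-2,10-dimethyltrideca-2,9,12-trien-6-yn-5-yl (Z)-2-methylbut-2-enoate | C=CC(O[Si](C)(C)C(C)(C)C)/C(C)=C(OC)\C(O)C#C[C@H](CC=C(C)C)OC(=O)/C(C)=C\C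
F2 | step 11 | (3S)-2-[3-(tert-butyldimethylsilyloxy)-6-hydroxy-5-methoxy-4-methylcyclohexa-1,4-dien-1-yl]-6-methylhepta-1,5-dien-3-yl (Z)-2-methylbut-2-enoate | C=C(C1=CC(O[Si](C)(C)C(C)(C)C)C(C)=C(OC)C1O)[C@H](CC=C(C)C)OC(=O)/C(C)=C\C
F3 | step 10 | (2E)-4-hydroxy-N,2-dimethoxy-N,3-dimethylhexa-2,5-dienamide | C=CC(O)/C(C)=C(OC)\C(=O)N(C)OC
F4 | step 10 | (2E)-4-(tert-butyldimethylsilyloxy)-N,2-dimethoxy-N,3-dimethylhexa-2,5-dienamide | C=CC(O[Si](C)(C)C(C)(C)C)/C(C)=C(OC)\C(=O)N(C)OC
F5 | step 10 | (2E)-4-(tert-butyldimethylsilyloxy)-2-methoxy-3-methylhexa-2,5-dienal | C=CC(O[Si](C)(C)C(C)(C)C)/C(C)=C(OC)\C=O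
F6 | step 12 | (3S)-2-(2,5-dihydroxy-3-methoxy-4-methylphenyl)-6-methylhepta-1,5-dien-3-yl (Z)-2-methylbut-2-enoate | C=C(c1cc(O)c(C)c(OC)c1O)[C@H](CC=C(C)C)OC(=O)/C(C)=C\C
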